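**Strategy**

- The target is a C2-symmetric diarylmethane: a single CH2 joins C1 of two identical, fully substituted benzene rings, each a 2,3,6-tribromo-4,5-dihydroxyphenyl group with no ring C–H.
- The retrosynthesis cuts one aryl C1–CH2 bond. This is possible because each C1 lies para to the 4-OH: one half can act as a para-quinone methide (electrophilic exocyclic CH2), the other as the same benzyl alcohol attacked at its own C1, whose CH2OH carbon then leaves as formaldehyde.
- Further back, the benzylic alcohol comes from the aldehyde, and the three C–Br bonds of each ring from bromination of protocatechualdehyde.
- Forward: no ring is built. The bought benzene ring is brominated at all three C–H positions, the formyl group is reduced, and the two halves are joined through the CH2 bridge in the last step.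
- Stereochemistry: there is none to set (no stereocentre, no stereogenic double bond); the quaternary carbon of the ipso adduct is transient.

Key step: step 3

Assumption: bromine is taken to enter protocatechualdehyde first ortho to the 4-hydroxyl, then para to the 3-hydroxyl, and last between the 3-hydroxyl and the formyl group. If the order differs, the same tribromide results, because all three ring C–H positions are replaced.

**Step 1**
Reactants: 1 3,4-dihydroxybenzaldehyde (protocatechualdehyde); 2 bromine
Product: 5 2,3,6-tribromo-4,5-dihydroxybenzaldehyde, via 3-bromo-4,5-dihydroxybenzaldehyde 3 (not isolated), via 2,3-dibromo-4,5-dihydroxybenzaldehyde 4 (not isolated)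
Conditions: Br2 (3.5 equiv, two portions), AcOH, 20 °C; then Fe powder (5 mol%), 60 °C; aq. NaHSO3 quench
Reagents that add atoms: bromine 2, BrBr
Why: Electrophilic aromatic bromination: every ring C–H of 1 is ortho or para to a hydroxyl, so two bromines should enter at 20 °C and FeBr3 formed from the iron should force the last position, flanked by the formyl group and a hydroxyl, while the anhydrous acidic medium disfavours ipso attack at the formyl-bearing carbon and the bisulfite quench returns any ortho-quinone to the catechol.

**Step 2**
Reactants: 5 2,3,6-tribromo-4,5-dihydroxybenzaldehyde
Product: 6 (2,3,6-tribromo-4,5-dihydroxyphenyl)methanol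
Conditions: NaBH4 (3 equiv), THF/H2O, 0 °C; cold aq. citric acid to pH 4, EtOAc extraction
Reagents that add atoms: none
Why: Borohydride reduction of an aldehyde: hydride adds to the formyl group while the aryl bromides are inert, the two phenoxides only consume extra reagent, and the cold, alcohol-free work-up at pH 4 releases the catechol from its borate and keeps the acid-labile 4-hydroxybenzylic alcohol from solvolysing.

**Step 3**
Reactants: 6 (2,3,6-tribromo-4,5-dihydroxyphenyl)methanol (two molecules)
Product: 8 bis(2,3,6-tribromo-4,5-dihydroxyphenyl)methane, via para-quinone methide 7 (not isolated)
Conditions: CF3SO3H (5 mol%), (CF3)2CHOH/MeNO2, 60 °C, slow argon sweep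
Reagents that add atoms: none
Why: Acid ionises the benzylic C–O bond of 6, assisted by the para 4-OH, to the quinone methide 7 (in equilibrium with its O-protonated benzylic cation), whose exocyclic CH2 is attacked by C1 of a second molecule of 6, the ring carbon para to that molecule's 4-OH; the resulting 4-benzyl-4-(hydroxymethyl)cyclohexadienone cation rearomatises by breaking its C1–CH2OH bond and expelling protonated formaldehyde. The closest known reaction type is the acid- or heat-induced self-condensation of 3,5-disubstituted 4-hydroxybenzyl alcohols to 4,4'-methylenebisphenols with loss of formaldehyde, the ipso substitution that also turns methylol groups into methylene bridges when phenolic resins cure; here it is carried over to a more electron-poor ring whose ipso carbon lies between two bromines, which is why a strongly ionising, non-nucleophilic medium is chosen. No ring closes and no stereocentre is set, the quaternary carbon of the ipso adduct being lost again on rearomatisation. The step needs C-attack at C1 instead of attack at oxygen or at a bromine-bearing carbon, and the substrate secures this because O-benzylation, dibenzyl ether formation and attack at C–Br are all reversible under acid and return the same cation, while C1 alone carries a substituent that can leave as a stabilised cation. Sweeping out formaldehyde makes that exit irreversible, and since neither 6 nor 8 has a ring C–H, no regioisomer or higher oligomer can arise, attack of 7 on the product being degenerate.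

**Compound list**

1 | 3,4-dihydroxybenzaldehyde (protocatechualdehyde) | O=Cc1ccc(O)c(O)c1 | starting material
2 | bromine | BrBr | starting material
3 | 3-bromo-4,5-dihydroxybenzaldehyde | O=Cc1cc(O)c(O)c(Br)c1 | intermediate
4 | 2,3-dibromo-4,5-dihydroxybenzaldehyde | O=Cc1cc(O)c(O)c(Br)c1Br | intermediate
5 | 2,3,6-tribromo-4,5-dihydroxybenzaldehyde | O=Cc1c(Br)c(O)c(O)c(Br)c1Br | intermediate
6 | (2,3,6-tribromo-4,5-dihydroxyphenyl)methanol | OCc1c(Br)c(O)c(O)c(Br)c1Br | intermediate
7 | 2,3,5-tribromo-6-hydroxy-4-methylidenecyclohexa-2,5-dien-1-one | C=C1C(Br)=C(O)C(=O)C(Br)=C1Br | intermediate
8 | bis(2,3,6-tribromo-4,5-dihydroxyphenyl)methane | Oc1c(O)c(Br)c(Cc2c(Br)c(O)c(O)c(Br)c2Br)c(Br)c1Br | target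

Total step count: 3. Longest linear sequence: 3 steps (1 to 8).

**Steps most likely to fail**

Step 3. The union may stall at the reversible ether stage (O-benzylation and dibenzyl ether formation) because C-attack at the electron-poor ipso carbon between two bromines is too slow. Formaldehyde may also be recaptured on the catechol oxygens instead of leaving the flask. Early loss of formaldehyde from 6 by ipso-protonation would not be a dead end, since the arene so formed has one free position para to a hydroxyl that 7 can benzylate to the same product.

The fallback uses known chemistry and reverses the order, making the bridge on electron-rich rings and adding bromine last. It sets out from 1 and comes back at 8. Reduction of 1 with NaBH4 (THF/H2O, 0 °C) should give 3,4-dihydroxybenzyl alcohol F1. Acid-catalysed Friedel–Crafts benzylation of a large excess of commercial catechol with F1 (p-toluenesulfonic acid, water, 80 °C) should take place mainly at the 4-position of catechol and give 4,4'-methylenedi(benzene-1,2-diol) F2, to be freed from minor regioisomers by crystallisation. Exhaustive bromination of F2 with bromine 2 (slight excess over 6 equiv, AcOH, 20 to 40 °C, NaHSO3 quench) should replace all six ring C–H bonds, each ortho or para to a hydroxyl, and give 8.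

Step 1. In the forced last bromination, bromine may attack ipso at the formyl-bearing carbon (para to the 4-OH) with loss of the formyl group, or the reaction may stop after two bromines.

The fallback carries the benzylic carbon at the ester level, where it cannot be expelled as a cation. It sets out from bromine 2 and comes back at 6, bypassing 5. Commercial methyl 3,4-dihydroxybenzoate is brominated with 2 under the conditions of step 1 to methyl 2,3,6-tribromo-4,5-dihydroxybenzoate F3. Reduction of F3 with excess i-Bu2AlH (CH2Cl2/THF, −78 to 0 °C, cold mildly acidic work-up) should give 6.

Step 2. The phenoxide formed under the basic hydride conditions may expel hydroxide to give the quinone methide, which borohydride would reduce further to the methylarene. The benzylic alcohol may also solvolyse or begin to self-condense during work-up.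

The fallback masks the para oxygen so that no quinone methide can form during the reduction. It sets out from 5 and comes back at 6. Acetylation of 5 (Ac2O, pyridine, catalytic 4-(dimethylamino)pyridine) should give 3,4,6-tribromo-5-formyl-1,2-phenylene diacetate F4. Reduction of the aldehyde with BH3·SMe2 (THF, 0 °C), which leaves aryl acetates untouched, should give 3,4,6-tribromo-5-(hydroxymethyl)-1,2-phenylene diacetate F5. Hydrolysis of both acetates with aqueous HCl in 1,4-dioxane at 50 °C should give 6, water being the only nucleophile present.

**Further compounds**

F1 | step 3 | 4-(hydroxymethyl)benzene-1,2-diol (3,4-dihydroxybenzyl alcohol) | OCc1ccc(O)c(O)c1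
F2 | step 3 | 4,4'-methylenedi(benzene-1,2-diol) | Oc1ccc(Cc2ccc(O)c(O)c2)cc1O
F3 | step 1 | methyl 2,3,6-tribromo-4,5-dihydroxybenzoate | COC(=O)c1c(Br)c(O)c(O)c(Br)c1Br
F4 | step 2 | 3,4,6-tribromo-5-formyl-1,2-phenylene diacetate | CC(=O)Oc1c(Br)c(C=O)c(Br)c(Br)c1OC(C)=O
F5 | step 2 | 3,4,6-tribromo-5-(hydroxymethyl)-1,2-phenylene diacetate | CC(=O)Oc1c(Br)c(CO)c(Br)c(Br)c1OC(C)=O
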